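1. The spring flask carries a leftover at 10.0 d: the L charged minus the L held in Q (one each) and in J (two each). It stands at 11.6 % of the Z charged, less than the 23.4 % of Z left. Since Z, Q and J add up to the Z charged, the leftover equals the excess of L charged plus Z left minus J.

all flasks: Z 0.10 M

| run | L | remark | time |
|---|---|---|---|
| spring | 0.11 M | the very flask that is asked about, followed so far |  |
| flask | 0.110 M |  | 25 d |

spring run (percent of the Z charged)

| time / d | Z / % | Q / % | J / % |
|---|---|---|---|
| 0.833 | 69.7 | 26.7 | 3.0 |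
| 1.67 | 56.0 | 37.5 | 7.1 |
| 4.00 | 37.1 | 47.9 | 15.4 |
| 10.0 | 23.4 | 55.6 | 21.4 |

(readings scatter by 0.5 percentage points)

* Z at 25 d, in percent of the Z charged
* Q at 25 d, in percent of the Z charged
* J at 25 d, in percent of the Z charged

2. At 10.0 d, [J]/([Q][leftover]) reads 33.2 L mol⁻¹. This sharing ratio is held fixed from here, as a reading with its scatter.

3. From 4.00 d to 10.0 d the fraction of Z left was 0.631, while the leftover fell from 31.3 %. That gives a loss of 0.358 d⁻¹ per unit of leftover.

4. With the leftover held at its 10.0 d value, Z at 25 d comes to 12.5 %. The ratio then puts the leftover at 6.68 %.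

5. The mean of the two leftovers gives Z 14.3 %, J 16.9 % and Q 68.8 %.

6. Decision: charge no more L and leave the flask to 25 d, since Q at 68.8 % stands above the 55.6 % read at 10.0 d.

The forecast gives Z 14.3 %, Q 69.2 % and J 16.5 %, with J lower than in this reckoning, on the ground that “J is near equilibrium with Q and L”.

The flask gives Z 14.7 %, Q 66.4 % and J 18.9 %.

    L ⇌ G (K = 0.570, k = 0.0550 h⁻¹)
    Z + L → Q (k = 0.270 L mol⁻¹ h⁻¹)
    L + Q ⇌ J (K = 61.0 L mol⁻¹, k = 0.150 L mol⁻¹ h⁻¹)

The leftover at 25 d is 5.77 % of the Z charged, or 0.00577 M, and it stands as free L, 0.00367 M, plus G, 0.00211 M. Reckoned on these values the sharing ratio is 49.3 L mol⁻¹, above the 33.2 L mol⁻¹ read at 10.0 d, and the reckoned J lies below the flask's.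

On the neighbour charged with 0.040 M of Z, the reading 33.2 L mol⁻¹ with Z taken as nil gives J 60.3 %. That flask gives J 62.4 %, Q 37.3 % and Z 0.302 %.

The runs come from a simulation for an exercise; scatter was added.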